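**Plan**
Cuts: (a) the CH2–aryl bond between the bridging methylene, which stays on flavan C8, and the only unsubstituted carbon of the acylphloroglucinol ring D; (b) the C8–CH2 bond, traced back through an 8-formyl group to an 8-bromide; (c) in ring D, the aryl–C(=O) bond and the O–CH3 bond.
Enabling feature: on ring A the C7 hydroxyl is ortho to C8–CH2, and C8 also lies next to O1 and para to O5. A leaving group on that CH2 can therefore be expelled with transient dearomatisation of ring A to an ortho-quinone methide (C7=O, C8=CH2). Ring D offers one nucleophilic CH between two OH groups.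
Forward order: no ring is built. Rings A, B and C arrive intact in (+)-catechin, and ring D comes from a C-methylated phloroglucinol. Ring A is armed at C8 (Br, then CHO, then free O7, then CH2NMe2), ring D is acylated and its oxygens are differentiated, and the halves are then joined.
Helpers: NMe2 leaves in the joining step. The benzyl ethers at O5, O3' and O4' leave in the neutral last step.
Stereochemistry: C2 (R) and C3 (S) are those of (+)-catechin (chiral pool). The ring B phenols stay benzylated through all basic or warm steps, so ring C cannot open and C2 cannot epimerise.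

Key step: step 10

Remark: the stereodescriptors of the SMILES decode as 2R,3S, the series of natural (+)-catechin. (+)-Catechin and 2-methylphloroglucinol are taken as commercial.

**Step 1**
Reactants: 1 (+)-catechin
Product: 2 (2R,3S)-5,7,3',4'-tetra-O-benzylcatechin (3-OH free)
Conditions: BnBr (4.4 equiv), K2CO3 (5 equiv), DMF, 0 °C to rt, Ar
Reagents that add atoms: benzyl bromide BrCc1ccccc1
Why: Williamson ether synthesis in which K2CO3 ionises only the four phenols and not the secondary C3 alcohol, while the mild base at or below room temperature under argon should leave the C2 and C3 stereocentres of the chiral pool material untouched.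

**Step 2**
Reactants: 2 (2R,3S)-5,7,3',4'-tetra-O-benzylcatechin
Product: 3 (2R,3S)-8-bromo-5,7,3',4'-tetra-O-benzylcatechin
Conditions: NBS (1.0 equiv), CH2Cl2, −78 °C to 0 °C
Reagents that add atoms: N-bromosuccinimide O=C1CCC(=O)N1Br
Why: Electrophilic aromatic bromination of the phloroglucinol-type ring A, which in 5,7-di-O-alkylated flavan-3-ols should go to C8 because C6 lies between two freely rotating benzyloxy groups whereas C8 has the tied-back ring oxygen O1 on one side, and one equivalent of NBS at low temperature should spare C6 and ring B.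

**Step 3**
Reactants: 3 (2R,3S)-8-bromo-5,7,3',4'-tetra-O-benzylcatechin
Product: 5 (2R,3S)-5,7,3',4'-tetra-O-benzyl-8-formylcatechin, via C8-lithiated lithium 3-alkoxide 4 (not isolated)
Conditions: n-BuLi (2.2 equiv), THF, −78 °C; DMF (5 equiv), −78 to 0 °C; H2O
Reagents that add atoms: N,N-dimethylformamide CN(C)C=O
Why: Bromine-lithium exchange followed by Bouveault aldehyde synthesis: the first equivalent of n-BuLi takes the C3-OH proton, the second exchanges the C8 bromide faster than it can deprotonate a benzylic ether CH2 at −78 °C, and 4 adds to DMF to give a hemiaminal alkoxide that collapses to the aldehyde only on aqueous quench, so no second addition can occur.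

**Step 4**
Reactants: 5 (2R,3S)-5,7,3',4'-tetra-O-benzyl-8-formylcatechin
Product: 6 (2R,3S)-5,3',4'-tri-O-benzyl-8-formylcatechin (7-OH and 3-OH free)
Conditions: BCl3 (2.2 equiv, 1 M in CH2Cl2), CH2Cl2, −78 °C; H2O
Reagents that add atoms: none
Why: Chelation-directed ether cleavage with BCl3: one equivalent is held as the C3 borate, the other bridges the aldehyde oxygen and O7 so that chloride removes that primary benzyl group by SN2 attack, whereas O5 (para, no chelate), the ring B ethers and the secondary, SN2-inaccessible C2-O1 bond of ring C should persist at −78 °C, which keeps C2 intact.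

**Step 5**
Reactants: 6 (2R,3S)-5,3',4'-tri-O-benzyl-8-formylcatechin
Product: 7 (2R,3S)-5,3',4'-tri-O-benzyl-8-(dimethylaminomethyl)catechin (phenolic Mannich base)
Conditions: Me2NH (2 M in THF, 3 equiv), NaBH(OAc)3 (1.5 equiv), THF, rt
Reagents that add atoms: dimethylamine CNC
Why: Reductive amination: the salicylaldehyde condenses with Me2NH to an iminium phenolate that NaBH(OAc)3 reduces at room temperature, a temperature at which the hydrogen-bonded Mannich base formed should not yet lose amine, so over-reduction to an 8-methyl group is not expected.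

**Step 6**
Reactants: 8 2-methylphloroglucinol
Product: 9 1-(2,4,6-trihydroxy-3-methylphenyl)-2-methylpropan-1-one
Conditions: i-PrCOCl (1.05 equiv), AlCl3 (3.5 equiv), CH2Cl2–PhNO2, 0 to 45 °C; aq. HCl
Reagents that add atoms: isobutyryl chloride CC(C)C(=O)Cl
Why: Friedel-Crafts acylation in which the two free ring positions are equivalent by symmetry, so only one monoketone can form, and the first acyl group deactivates the ring towards a second one.

**Step 7**
Reactants: 9 1-(2,4,6-trihydroxy-3-methylphenyl)-2-methylpropan-1-one
Product: 10 1-[4,6-bis(benzyloxy)-2-hydroxy-3-methylphenyl]-2-methylpropan-1-one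
Conditions: BnBr (2.05 equiv), K2CO3 (2.2 equiv), acetone, reflux
Reagents that add atoms: benzyl bromide BrCc1ccccc1
Why: Williamson ether synthesis under steric and hydrogen-bond control: the 4-OH para to the ketone is the most acidic and reacts first, and of the two ortho hydroxyls the 6-OH next to a ring hydrogen should be alkylated in preference to the 2-OH, which is wedged between acyl and methyl groups and keeps the hydrogen bond to the carbonyl.

**Step 8**
Reactants: 10 1-[4,6-bis(benzyloxy)-2-hydroxy-3-methylphenyl]-2-methylpropan-1-one
Product: 11 1-[4,6-bis(benzyloxy)-2-methoxy-3-methylphenyl]-2-methylpropan-1-one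
Conditions: MeI (3 equiv), K2CO3 (3 equiv), DMF, 50 °C
Reagents that add atoms: iodomethane CI
Why: Williamson methylation of the remaining chelated, hindered phenol, for which the small electrophile MeI in warm DMF suffices, while K2CO3 is too weak to enolise the branched aryl ketone.

**Step 9**
Reactants: 11 1-[4,6-bis(benzyloxy)-2-methoxy-3-methylphenyl]-2-methylpropan-1-one
Product: 12 1-(4,6-dihydroxy-2-methoxy-3-methylphenyl)-2-methylpropan-1-one
Conditions: H2 (1 atm), 10% Pd/C, EtOAc, rt
Reagents that add atoms: none
Why: Catalytic hydrogenolysis of aryl benzyl ethers, which is fast at 1 atm, whereas the di-ortho-substituted, twisted aryl ketone and the methyl ether should not react.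

**Step 10**
Reactants: 7 (2R,3S)-5,3',4'-tri-O-benzyl-8-(dimethylaminomethyl)catechin; 12 1-(4,6-dihydroxy-2-methoxy-3-methylphenyl)-2-methylpropan-1-one
Product: 14 5,3',4'-tri-O-benzylpilosanol B, via ring A ortho-quinone methide 13 (not isolated)
Conditions: 7 (1 equiv), 12 (1.5 equiv), degassed 1,4-dioxane, 85 °C, slow Ar stream
Reagents that add atoms: none
Why: Proton transfer from the acidic 4-OH of 12 (para to the ketone) to the amine of 7 gives an ammonium phenolate pair, and on warming the C7 oxygen pushes Me2NH out of C8–CH2 (E1cB-like), which dearomatises ring A to the ortho-quinone methide 13 (C7=O, C8=CH2) right next to its nucleophile. The phenolate of 12 then adds through its only unsubstituted ring carbon (C5, between the 4- and 6-oxygens) to the exocyclic CH2 in a 1,4-addition, and tautomerisation of the resulting cyclohexadienone restores both aromatic rings, which makes C–C bond formation the thermodynamic sink. The closest known reaction type is the C-alkylation of acylphloroglucinols and other vinylogous acids by phenolic Mannich bases through ortho-quinone methides, the standard entry to methylene-bridged bis-phloroglucinols. No ring is closed and no stereocentre is created; C2 and C3 are spectators, and the benzyl ethers on ring B block the para-quinone-methide opening of ring C by which free catechins epimerise at C2 in warm basic media. The selectivities needed are site (secured because C8 alone carries the CH2, only O7 and not the ring oxygen O1 can become the carbonyl, and ring D has one free carbon), C- over O-alkylation (O-adducts are ortho-hydroxybenzyl aryl ethers that revert to 13) and cross- over self-coupling at C6 of a second flavan (secured by the anionic, far more nucleophilic partner used in excess and by the 5-O-benzyl group flanking C6). Removal of Me2NH in the argon stream should prevent re-addition of the amine and keep the medium close to neutral, which also limits retro-addition and methylene scrambling.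

**Step 11**
Reactants: 14 5,3',4'-tri-O-benzylpilosanol B
Product: 15 pilosanol B
Conditions: H2 (1 atm), 20% Pd(OH)2/C, THF–MeOH, rt
Reagents that add atoms: none
Why: Catalytic hydrogenolysis of the three aryl benzyl ethers under neutral conditions, which should touch neither the diarylmethane bridge, the hydrogen-bonded ketone nor the C2-O1 bond, so that C2 and C3 reach the target with the configuration of (+)-catechin.

**Compound list**
1 | (+)-catechin, (2R,3S)-2-(3,4-dihydroxyphenyl)chromane-3,5,7-triol | c1c(O)cc(O)c2c1O[C@H](c1ccc(O)c(O)c1)[C@@H](O)C2 | starting material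
2 | (2R,3S)-5,7,3',4'-tetra-O-benzylcatechin | c1c(OCc2ccccc2)cc(OCc2ccccc2)c2c1O[C@H](c1ccc(OCc3ccccc3)c(OCc3ccccc3)c1)[C@@H](O)C2 | intermediate
3 | (2R,3S)-8-bromo-5,7,3',4'-tetra-O-benzylcatechin | Brc1c(OCc2ccccc2)cc(OCc2ccccc2)c2c1O[C@H](c1ccc(OCc3ccccc3)c(OCc3ccccc3)c1)[C@@H](O)C2 | intermediate
4 | C8-lithiated lithium 3-alkoxide of tetra-O-benzylcatechin | [Li]c1c(OCc2ccccc2)cc(OCc2ccccc2)c2c1O[C@H](c1ccc(OCc3ccccc3)c(OCc3ccccc3)c1)[C@@H](O[Li])C2 | intermediate
5 | (2R,3S)-5,7,3',4'-tetra-O-benzyl-8-formylcatechin | O=Cc1c(OCc2ccccc2)cc(OCc2ccccc2)c2c1O[C@H](c1ccc(OCc3ccccc3)c(OCc3ccccc3)c1)[C@@H](O)C2 | intermediate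
6 | (2R,3S)-5,3',4'-tri-O-benzyl-8-formylcatechin | O=Cc1c(O)cc(OCc2ccccc2)c2c1O[C@H](c1ccc(OCc3ccccc3)c(OCc3ccccc3)c1)[C@@H](O)C2 | intermediate
7 | (2R,3S)-5,3',4'-tri-O-benzyl-8-(dimethylaminomethyl)catechin | CN(C)Cc1c(O)cc(OCc2ccccc2)c2c1O[C@H](c1ccc(OCc3ccccc3)c(OCc3ccccc3)c1)[C@@H](O)C2 | intermediate
8 | 2-methylphloroglucinol (2-methylbenzene-1,3,5-triol) | Cc1c(O)cc(O)cc1O | starting material
9 | 1-(2,4,6-trihydroxy-3-methylphenyl)-2-methylpropan-1-one | CC(C)C(=O)c1c(O)cc(O)c(C)c1O | intermediate
10 | 1-[4,6-bis(benzyloxy)-2-hydroxy-3-methylphenyl]-2-methylpropan-1-one | CC(C)C(=O)c1c(O)c(C)c(OCc2ccccc2)cc1OCc1ccccc1 | intermediate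
11 | 1-[4,6-bis(benzyloxy)-2-methoxy-3-methylphenyl]-2-methylpropan-1-one | COc1c(C)c(OCc2ccccc2)cc(OCc2ccccc2)c1C(=O)C(C)C | intermediate
12 | 1-(4,6-dihydroxy-2-methoxy-3-methylphenyl)-2-methylpropan-1-one | COc1c(C)c(O)cc(O)c1C(=O)C(C)C | intermediate
13 | ring A ortho-quinone methide (C7=O, C8=CH2) of 5,3',4'-tri-O-benzylcatechin | C=C1C(=O)C=C(OCc2ccccc2)C2=C1O[C@H](c1ccc(OCc3ccccc3)c(OCc3ccccc3)c1)[C@@H](O)C2 | intermediate
14 | 5,3',4'-tri-O-benzylpilosanol B | COc1c(C)c(O)c(Cc2c(O)cc(OCc3ccccc3)c3c2O[C@H](c2ccc(OCc4ccccc4)c(OCc4ccccc4)c2)[C@@H](O)C3)c(O)c1C(=O)C(C)C | intermediate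
15 | pilosanol B | COc1c(C)c(O)c(Cc2c(O)cc(O)c3c2O[C@H](c2ccc(O)c(O)c2)[C@@H](O)C3)c(O)c1C(=O)C(C)C | target

Total step count: 11
Longest linear sequence: 7 steps (1, 2, 3, 4, 5, 10, 11)

**Steps most likely to fail**

**Step 10.** The transient quinone methide may be captured by C6 of a second flavan unit. Amine loss may also need a temperature at which retro-addition already scrambles the methylene bridge between the phenolic rings.

The fallback leaves the neutral quinone methide manifold for a cationic Friedel-Crafts benzylation in the fully benzylated series. There the flavan has no free phenol, C6 is flanked by two benzyloxy groups, and no retro-addition from ring A is possible. It sets out from 5.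
- Reduction with NaBH4 (THF–MeOH, 0 °C) should give (2R,3S)-5,7,3',4'-tetra-O-benzyl-8-(hydroxymethyl)catechin F1.
- Catalytic TsOH·H2O (CH2Cl2, −20 °C) should ionise F1 to the 2,4,6-trialkoxybenzyl cation in the presence of excess 12. Attack of the free ring carbon of 12 should give 5,7,3',4'-tetra-O-benzylpilosanol B F2.
- Hydrogenolysis of the four benzyl ethers (H2, Pd(OH)2/C, THF–MeOH) comes back to the route at 15.

**Step 4.** The Lewis acid may open ring C at the C2–O1 bond and erode the C2 configuration, or further benzyl groups may be lost.

The fallback gives up selective unmasking and frees all phenols at once. It relies on the fact that only O7 is ortho-conjugated with C8–CH2. It sets out from 3.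
- Exchange to 4 as in step 3, then a quench with N,N-dimethylmethyleneiminium iodide (2.5 equiv, −78 °C to rt), should give (2R,3S)-5,7,3',4'-tetra-O-benzyl-8-(dimethylaminomethyl)catechin F3.
- Hydrogenolysis (H2, 10% Pd/C, EtOAc–THF, rt), stopped after four equivalents of H2, should give 8-(dimethylaminomethyl)-(+)-catechin F4. This counts on aryl benzyl ethers cleaving faster than the benzylic C–N bond of an unprotonated, electron-rich tertiary amine.
- Warming F4 with excess 12, which also buffers the medium (degassed MeCN, 50 °C), should pass through the unprotected ring A ortho-quinone methide F5 and come back to the route directly at 15.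

**Step 7.** Discrimination between the two ortho hydroxyl groups may be poor in the second alkylation.

The fallback inverts the logic from selective protection to selective unmasking. It sets out from 9.
- Exhaustive benzylation (excess BnBr, K2CO3, DMF, 60 °C) should give 1-[2,4,6-tris(benzyloxy)-3-methylphenyl]-2-methylpropan-1-one F6.
- BCl3 (1 equiv, CH2Cl2, −78 °C) should then cleave the ketone-chelated ortho ether that is most congested and twisted out of conjugation. This is the 2-O-benzyl group between the acyl and methyl groups, and its cleavage comes back to the route at 10.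

**Further compounds**
F1 | step 10 | (2R,3S)-5,7,3',4'-tetra-O-benzyl-8-(hydroxymethyl)catechin | OCc1c(OCc2ccccc2)cc(OCc2ccccc2)c2c1O[C@H](c1ccc(OCc3ccccc3)c(OCc3ccccc3)c1)[C@@H](O)C2
F2 | step 10 | 5,7,3',4'-tetra-O-benzylpilosanol B | COc1c(C)c(O)c(Cc2c(OCc3ccccc3)cc(OCc3ccccc3)c3c2O[C@H](c2ccc(OCc4ccccc4)c(OCc4ccccc4)c2)[C@@H](O)C3)c(O)c1C(=O)C(C)C
F3 | step 4 | (2R,3S)-5,7,3',4'-tetra-O-benzyl-8-(dimethylaminomethyl)catechin | CN(C)Cc1c(OCc2ccccc2)cc(OCc2ccccc2)c2c1O[C@H](c1ccc(OCc3ccccc3)c(OCc3ccccc3)c1)[C@@H](O)C2
F4 | step 4 | 8-(dimethylaminomethyl)-(+)-catechin | CN(C)Cc1c(O)cc(O)c2c1O[C@H](c1ccc(O)c(O)c1)[C@@H](O)C2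
F5 | step 4 | unprotected ring A ortho-quinone methide of (+)-catechin (C7=O, C8=CH2) | C=C1C(=O)C=C(O)C2=C1O[C@H](c1ccc(O)c(O)c1)[C@@H](O)C2
F6 | step 7 | 1-[2,4,6-tris(benzyloxy)-3-methylphenyl]-2-methylpropan-1-one | CC(C)C(=O)c1c(OCc2ccccc2)c(C)c(OCc2ccccc2)cc1OCc1ccccc1
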